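The route rests on cutting the bond between the benzylic CH2 (C3 of the propanoate) and ring carbon C1 of the catechol ring. The feature exploited is that C3, C2 and the ester carbonyl map onto an acrylate, whose unsubstituted terminus takes up an aryl group regiospecifically, while the ring position (para to O4, meta to O3) is fixed by a halogen. A Mizoroki–Heck coupling of 1,2-bis(benzyloxy)-4-bromobenzene with hexadecyl acrylate therefore forms this bond in one operation, one oxidation level high, as a cinnamate. The detour is free: a single hydrogenation saturates the C2–C3 alkene and removes both benzyl ethers.

Key step: step 1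

Remark: 1,2-bis(benzyloxy)-4-bromobenzene and hexadecyl acrylate are taken as purchased materials; the acrylate is used as sold, with its phenolic stabiliser.

Step 1
Reactants: 1 1,2-bis(benzyloxy)-4-bromobenzene; 2 hexadecyl acrylate (hexadecyl prop-2-enoate, 1.3 equiv)
Product: 3 hexadecyl (E)-3-[3,4-bis(benzyloxy)phenyl]prop-2-enoate
Conditions: Pd(OAc)2 (2 mol%), P(o-tol)3 (6 mol%), NaOAc (1.5 equiv), n-Bu4NBr (0.2 equiv), DMA, 120 °C, argon
Reagents that add atoms: none
Why: Mizoroki–Heck reaction: zerovalent palladium, formed in situ from Pd(OAc)2 and P(o-tol)3, inserts into the C–Br bond of 1, the arylpalladium bromide adds syn across the C=C of 2 with the aryl group going to the unsubstituted terminal carbon, and syn β-hydride elimination releases the cinnamate 3 while NaOAc takes up HBr and returns zerovalent palladium. The closest known reaction type is the Heck coupling of electron-rich bromoarenes such as 4-bromoanisole or 4-bromoveratrole with alkyl acrylates under Pd(OAc)2/triarylphosphine catalysis in DMA with NaOAc. No ring is closed and no stereocentre is formed; the alkene should be (E) because aryl and ester groups avoid each other in the conformer that undergoes β-hydride elimination, and its geometry is erased in step 2 in any case. Three selectivities are needed: the ring position is fixed by the bromine of 1 (para to one benzyloxy group, meta to the other), arylation at the terminal rather than the internal alkene carbon follows from the polarisation and the free terminus of the acrylate, and a second arylation is held back by the excess of 2 and the lower reactivity of the β-substituted cinnamate. The benzyl ethers and the hexadecyl ester should be inert to the weak base and to palladium in the absence of hydrogen.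

Step 2
Reactants: 3 hexadecyl (E)-3-[3,4-bis(benzyloxy)phenyl]prop-2-enoate
Product: 5 hexadecyl 3-(3,4-dihydroxyphenyl)propanoate, via saturated dibenzyl ether 4 (not isolated)
Conditions: H2 (1 atm), 10% Pd/C, THF/EtOAc 1:1, rt; filtration through Celite under argon
Reagents that add atoms: none
Why: Heterogeneous catalytic hydrogenation over palladium should saturate the conjugated C=C first (giving 4) and then cleave both aryl benzyl ethers by hydrogenolysis with release of toluene; the alkyl ester and the catechol ring are not reduced at 1 atm and room temperature, the alcohol-free solvent excludes transesterification, and no stereocentre is involved.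

Compound list
1 | 1,2-bis(benzyloxy)-4-bromobenzene | Brc1ccc(OCc2ccccc2)c(OCc2ccccc2)c1 | starting material
2 | hexadecyl acrylate (hexadecyl prop-2-enoate) | CCCCCCCCCCCCCCCCOC(=O)C=C | starting material
3 | hexadecyl (E)-3-[3,4-bis(benzyloxy)phenyl]prop-2-enoate | CCCCCCCCCCCCCCCCOC(=O)/C=C/c1ccc(OCc2ccccc2)c(OCc2ccccc2)c1 | intermediate
4 | hexadecyl 3-[3,4-bis(benzyloxy)phenyl]propanoate | CCCCCCCCCCCCCCCCOC(=O)CCc1ccc(OCc2ccccc2)c(OCc2ccccc2)c1 | intermediate
5 | hexadecyl 3-(3,4-dihydroxyphenyl)propanoate | CCCCCCCCCCCCCCCCOC(=O)CCc1ccc(O)c(O)c1 | target

Total step count: 2
Longest linear sequence: 2

Steps most likely to fail (the route has only two steps, so both are listed, the riskier first)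

Step 1. Oxidative addition into the electron-rich C–Br bond may be slow, so that the catalyst aggregates to palladium black before conversion is complete, and the acrylate may oligomerise thermally at 120 °C. The fallback sets out from 1 and comes back to the route at 4. Bromine–lithium exchange on 1 (n-BuLi, THF, −78 °C), trapping with B(OiPr)3 and hydrolysis with aqueous HCl should give [3,4-bis(benzyloxy)phenyl]boronic acid F1. A rhodium-catalysed 1,4-addition of F1 to 2 ([Rh(OH)(cod)]2, cod = cycloocta-1,5-diene, dioxane/H2O 10:1, 40 °C; Hayashi–Miyaura-type conjugate addition) would then form the same aryl–CH2 bond at the saturated oxidation level. It would give 4, here isolated, which the conditions of step 2 debenzylate to 5.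

Step 2. The hydrogenolysis may stall after saturation of the alkene or after loss of the first benzyl group, through catalyst poisoning by traces of phosphine or bromide carried over from step 1 or through poor solubility of the waxy substrate. The catechol may also be oxidised by air during filtration. The fallback sets out from 3 and comes back to the route at 5, and it separates the two tasks of step 2. BCl3 with pentamethylbenzene as benzyl-cation scavenger (CH2Cl2, −78 °C) should cleave both aryl benzyl ethers without touching the ester or the alkene and give hexadecyl (E)-3-(3,4-dihydroxyphenyl)prop-2-enoate F2. A short hydrogenation (H2, 1 atm, Pd/C, EtOAc, rt), which then only has to saturate the conjugated alkene, would give 5.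

Further compounds
F1 | step 1 | [3,4-bis(benzyloxy)phenyl]boronic acid | OB(O)c1ccc(OCc2ccccc2)c(OCc2ccccc2)c1
F2 | step 2 | hexadecyl (E)-3-(3,4-dihydroxyphenyl)prop-2-enoate | CCCCCCCCCCCCCCCCOC(=O)/C=C/c1ccc(O)c(O)c1
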